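Target, by the candidate steps, costs one partner each, and each protic impurity can take a further partner into quenched reagent. The flasks on the bench and the runs so far are these:

| setting | teal | grey | violet | ash | alder | maple | larch | elm |
|---|---|---|---|---|---|---|---|---|
| substrate | 0.065 M | 0.24 M | 0.050 M | 0.050 M | 0.20 M | 0.050 M | 0.080 M | 0.15 M |
| partner | 0.060 M | 0.060 M | 0.060 M | 0.0600 M | 0.0400 M | 0.0300 M | 0.250 M | 0.0600 M |
| protic impurity | 5 mM | 5 mM | 13 mM | 5.00 mM | 15.0 mM | 8.00 mM | 20.0 mM | 5.00 mM |
| free catalyst | 7 mM | 7 mM | 7 mM | 7.0 mM | 7.0 mM | 10 mM | 7.0 mM | 10 mM |
| remark | run made earlier | run made earlier | run made earlier |  |  |  |  |  |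
| time |  |  |  | 2.5 d | 2.5 d | 2.5 d | 2.5 d | 2.5 d |

- teal (time / h: target / %): 2.50: 12.5; 4.00: 22.8; 6.00: 35.5; 10.0: 52.2; 20.0: 72.1; 30.0: 79.1
- grey (time / h: target / %): 2.50: 5.6; 4.00: 8.6; 6.00: 12.6; 10.0: 18.7; 20.0: 23.1; 30.0: 23.9
- violet (time / h: target / %): 2.50: 14.1; 5.00: 32.0; 8.00: 47.5; 15.0: 68.5; 30.0: 83.6

(standard deviation of a reading: 1 percentage point)

* ranking by amount of target, in percent of the substrate charged, from high to low, at 2.5 d (ash / alder / maple / larch / elm)
* the same order at 6.0 h (ash / alder / maple / larch / elm)
* the amount of target, in percent of the substrate charged of the flask you put first, at 2.5 d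
* the amount of target, in percent of the substrate charged of the flask you put last, at 2.5 d

- candidate steps: substrate + free catalyst -> catalyst intermediate A; partner + catalyst intermediate A <-> catalyst intermediate B; catalyst intermediate B -> released group + catalyst intermediate C; catalyst intermediate C -> catalyst intermediate D; catalyst intermediate D -> free catalyst + target; substrate + released group -> side product; partner + protic impurity -> quenched reagent
- no earlier run changes the charge of free catalyst; that part of a forecast is a guess

Grey, with [substrate] far over [partner], lies flat at its end, at 23.1 % and then 23.9 %. Charged partner corresponds to 25.0 % of grey's substrate, and partner less impurity to 22.9 %. With a scatter of 1 percentage point, the reading cannot separate the two, so the reckoning here makes a choice: the impurity costs its full charge, since its step has no way back.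

Alder is then expected to end at 12.5 %: charged [partner] less charged [protic impurity], over charged [substrate], the usable-partner ceiling. Maple has 44.0 % and elm 36.7 %, so partner is the limiting reagent in these flasks, and alder stands lower than the other two. Time does not enter the ceiling, so waiting does not raise it, and at fixed [partner] and [protic impurity] extra substrate lowers it. Ash reckons to 110 % and larch to 288 %. Both exceed the substrate charged, so the ceiling does not rank them, nor does it rank anything at 6.0 h.

The forecast gives larch > ash > maple > elm > alder at 2.5 d and ash > larch > maple > elm > alder at 6.0 h, with larch at 91 % and alder at 14 %, and says: “The ash and larch order is uncertain”. Its alder stands above the ceiling reckoned here.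

    substrate + free catalyst → catalyst intermediate A (k = 28.0 M⁻¹ h⁻¹)
    partner + catalyst intermediate A ⇌ catalyst intermediate B (K = 17.0 M⁻¹, k = 76.0 M⁻¹ h⁻¹)
    catalyst intermediate B → released group + catalyst intermediate C (k = 4.50 h⁻¹)
    catalyst intermediate C → catalyst intermediate D (k = 41.0 h⁻¹)
    catalyst intermediate D → free catalyst + target (k = 7.20 h⁻¹)
    substrate + released group → side product (k = 1.10 M⁻¹ h⁻¹)
    partner + protic impurity → quenched reagent (k = 210 M⁻¹ h⁻¹)

The flasks give ash > larch > maple > elm > alder at 2.5 d and larch > ash > maple > elm > alder at 6.0 h, with ash at 86.8 %, larch at 82.7 %, and alder at 12.5 % against its ceiling of 12.5 %. In ash, the half-life of partner by quenching, concentrations held as charged, is 0.66 h, shorter than the 0.18 d by forward binding to catalyst intermediate A at 0.234 d. At 2.50 d, ash holds 0.00500 M of quenched reagent, its full impurity charge. A further flask, ash with 0.20 M of substrate, has a ceiling of 27.5 % and gives 27.5 % of target.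

Readings and results come from a simulation for substances that don't exist; noise was put on by code.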